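## Structural features

The target is a flavonol 3-methyl ether whose ring B is a quinone: a 4H-chromen-4-one (benzo ring A fused to pyranone ring C along C4a–C8a) is joined through the single bond C2–C1′ to a 1,4-benzoquinone (ring B) with methoxy groups at C2′ and C4′ and carbonyls at C3′ and C6′. Ring A has a free hydroxyl at C5, hydrogen-bonded to the C4 carbonyl, and a methoxy group at C7; ring C has a methoxy group at C3. There is no stereocentre, so no two stereocentres stand next to each other; the C2–C1′ bond is flanked by the C3 methoxy group, the C2′ methoxy group and the C6′ carbonyl, so ring B is twisted out of the chromenone plane, but no configuration has to be controlled. The fragile part is the methoxyquinone, a vinylogous ester and Michael acceptor that tolerates neither nucleophiles, strong bases, organometallic reagents nor reductants; the pyranone can also be opened by hard nucleophiles at C2. The real difficulty is the differentiation of nine oxygen atoms on a nineteen-carbon molecule: one free phenol beside four methyl ethers, an oxygen at C3 that a plain flavone synthesis does not supply, a quinone that must be revealed last, and a C2–C1′ bond to a ring B carbon with two ortho substituents. The key step uses the arrangement in ring A: O1 sits on C8a, the acyl carbon C4 on the neighbouring C4a, and the C5 oxygen on the next carbon, which is the pattern left when an oxygen nucleophile and its own acyl group add across the C4a–C8a bond of a 3-alkoxyaryne.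

## Logic of the disconnections

20 from 19. The two ring B carbonyls (C3′=O and C6′=O) are traced back to aryl methyl ethers; no skeletal bond is cut, only two O–CH3 bonds are restored. The reason is that the quinone cannot survive any of the earlier chemistry. The gain is a robust tetra-alkoxy arene as ring B throughout. The forward oxidation must attack only ring B, and there only the one para pair of ethers, with the C5 phenol free.

19 from 17. The C5 hydroxyl is traced back to a methyl ether (forward: one O–CH3 bond is cut). The C5 oxygen is the substituent that steers the aryne step, and as a methyl ether it is inert to fluoride, carbonate and amide bases. The gain is that ring A carries only one kind of oxygen substituent and comes from 1. The demand is the cleavage of one methyl ether out of seven, which must rely on the peri relationship to the C4 carbonyl.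

17 from 16, and 16 from 14. The C3–O bond is cut, together with its O–CH3 bond. C3 is the only C–H of ring C and lies next to the C4 carbonyl, so oxygen can be brought in late by metalation. The gain is that the three carbons of ring C can come from a plain alkynoic acid. The demand is metalation at C3 and not at C6, C8 or C5′, without opening of ring C.

14 from 13. The O1–C2 bond is cut (retro-oxa-Michael), which opens ring C to a phenol and an ynone. The gain is an acyclic link between the two arenes with no ring C regiochemistry left to set. The forward closure must be 6-endo and not 5-exo.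

13 from 7 and 11. O1–C8a and C4a–C4 are cut together; this is the key disconnection. Both bonds leave adjacent ring A carbons, and the C5 oxygen stands beside C4a, so ring A maps onto a 3-alkoxyaryne and the rest onto a carboxylic acid. The gain is two fragments of similar size, no free phenol to protect and no Friedel–Crafts acylation. The demands are oxygen attack at the aryne carbon remote from the methoxy group and acyl migration faster than protonation. Re-derivation of the atom mapping of 7 (silicon on the future C4a, sulfonate on the future C8a) and of 11 (the future quinone carbons C3′ and C6′ both carry methoxy groups) shows both structures to be consistent with 20; no correction is needed.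

7 from 5, 2 and 1. The S–O bond of the sulfonate, the C–Si bond at the future C4a and the carbamate C–O bond are cut in turn. The carbamate exists to direct lithium to the carbon between it and a methoxy group; it is then exchanged for the sulfonate. The gain is 1, which already holds all three ring A oxygens. The demand is metalation between carbamate and methoxy, not between the two methoxy groups.

11 from 9 and 10, and 9 from 8. The C1′–C(sp) bond (the future C2–C1′ bond) is cut, then the C–I bond. The reason is that 8 has only two C–H positions and they are equivalent, so the halogenation needs no regiocontrol. The gain is two bought compounds. The demand is a coupling at a di-ortho-substituted, electron-rich iodide under conditions mild enough to keep the carboxyl group.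

## Other disconnections considered

Alternative 1: The cut goes through C4–C4a and O1–C2, so ring C is assembled in one operation from phloroglucinol A2 and the α-methoxy β-ketoester A3 (ethyl 2-methoxy-3-oxo-3-(2,3,4,6-tetramethoxyphenyl)propanoate).
- Forward step: the two are heated without solvent at about 250 °C. A3 should lose its alkoxy group to give an acylketene that C-acylates A2 (C4–C4a), and the aryl ketone then condenses with the neighbouring phenol (O1–C2) to give chromenone A1.
- In its favour: ring A is symmetrical, so there is no regiochemical question. The C3 methoxy group and the free C5 hydroxyl are present from the start, so no C3 oxidation and no selective demethylation are needed. One 7-O-methylation of A1 (the non-chelated, more acidic hydroxyl) would reach 19, and the final oxidation is shared.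
- Against it here: the ketone carbonyl of A3 lies between two ortho methoxy groups, so the ring-closing condensation must occur at a hindered, electron-rich carbonyl, at a temperature where polyphenols and polyethers can decompose. The partition between chromone and coumarin in such a condensation is controlled by temperature alone. A3 itself needs two or three steps from 8.
- Comparison: on step economy this alternative is the better one (about six steps against eleven). On structure it is also better, since it sets all the oxygen substituents of rings A and C without a protecting-group change. On mechanism the chosen plan is better: each bond forms in a directed process below 130 °C and the two halves are joined in solution. On the mono-functionalisation of ring A oxygens (7-O-methylation there, 5-O-demethylation here) the two are equal.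

Alternative 2: The cut is C4a–C5, inside ring A, which is folded from a polyketide chain masked as the 4-hydroxy-2-pyranone A5.
- Forward step: Mg(OMe)2 in methanol should open the lactone of A5 to the magnesium chelate of a methyl 3,5,7-trioxo ester. The methylene between the C5 and C7 carbonyls then attacks the ester carbon (Claisen condensation) and the ring aromatises to the trihydroxyphenyl enone A4.
- After it: A4 would still need an oxidative ring closure (O1–C2, for example iodine in DMSO) to reach A1, followed by the end game of Alternative 1.
- In its favour: it is biomimetic, the phloroglucinol pattern of ring A and the C3 methoxy group come from the chain itself, and the key event needs no halide, no palladium and no low temperature.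
- Against it here: A5 must be made by acylating a pyranone dianion with an α-methoxycinnamate. The open triketo ester can also fold by aldol condensation or simply re-lactonise. The enol ether geometry and the enone must survive methoxide. An extra oxidation follows the key step. Ring A is built from scratch although 1 is cheap.
- Comparison: on structure it equals the chosen plan in delivering the whole carbon skeleton in the key step, and is better in delivering the C3 methoxy group and a free C5 hydroxyl at once. On mechanism the chosen plan is better, because the aryne insertion has one directed mode while the Claisen/aldol choice rests only on the magnesium template. On step economy the two are about equal (roughly four steps to A5 and four after A4).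

Alternative 3: The cut removes C4 as carbon monoxide A9, breaking C4a–C4 and C3–C4 and leaving the ring A iodide A7 and the ring B ketone A8.
- Forward step: Pd(dba)2 with Xantphos, A9 and NaN(SiMe3)2. Oxidative addition of A7 to zerovalent palladium, insertion of A9 and attack of the sodium enolate of A8 on the acylpalladium species should give the 1,3-diketone A6. Its one stereocentre is racemic and is lost on cyclisation.
- After it: acid would remove the acetal and close ring C by cyclodehydration to 17, after which steps 10 and 11 are shared.
- In its favour: it is convergent, the C3 methoxy group is carried in A8, and the whole route would take about seven steps.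
- Against it here: A7 is di-ortho-substituted and electron-rich, so oxidative addition is slow and the acylpalladium is hindered. The enolate of A8 is an α-alkoxy enolate next to a 2,6-disubstituted aryl group. A toxic gas is required. The acetal is normally introduced with a carcinogenic α-chloro ether. The iodination of ring A must go between the two different oxygen functions, not between the two methoxy groups.
- Comparison: on step economy the alternative is better by three or four steps, and it avoids the separate C3 hydroxylation. On structure both plans attach C4 to C4a; the alternative needs O1 present and protected beforehand, whereas the chosen plan forms O1–C8a in the same event without a protecting group. On mechanism the ortho substituent is a liability there (hindrance in a catalytic cycle) and the control element here. On safety the chosen plan is at least equal (a sealed tube at 125 °C against a toxic gas).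

Key step: step 6

Assumption: 11 is charged as the free acid and becomes its caesium salt in the flask with the first equivalent of CsF; 1, 8 and 10 are bought.

Step 1
Reactants: 1 3,5-dimethoxyphenol
Product: 2 3,5-dimethoxyphenyl N-(propan-2-yl)carbamate
Conditions: i-PrNCO (1.3 equiv), Et3N (0.2 equiv), CH2Cl2, rt
Reagents that add atoms: isopropyl isocyanate, CC(C)N=C=O
Why: Base-catalysed addition of the phenol O–H across the isocyanate gives the secondary carbamate, which is the directing group for step 2 and can later be removed under mild E1cB conditions.

Step 2
Reactants: 2 3,5-dimethoxyphenyl N-(propan-2-yl)carbamate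
Product: 5 3,5-dimethoxy-2-(trimethylsilyl)phenyl N-(propan-2-yl)carbamate, via N-silyl carbamate 3 (not isolated), via C-silyl N-silyl carbamate 4 (not isolated)
Conditions: TMSOTf, TMEDA, Et2O, 0 °C to rt; n-BuLi, TMEDA, −78 °C; TMSCl, −78 °C to rt; aq NaHSO4
Reagents that add atoms: chlorotrimethylsilane, C[Si](C)(C)Cl; trimethylsilyl trifluoromethanesulfonate, C[Si](C)(C)OS(=O)(=O)C(F)(F)F (N-silyl group of 3 and 4 only)
Why: Directed ortho-metalation: the N–H is masked in the flask as 3, n-BuLi/TMEDA removes the proton at C2, which lies between the carbamate (the strongest director present) and a methoxy group and is preferred over C4 between two methoxy groups (C6 is equivalent to C2 by symmetry); silylation gives 4 and the acidic work-up hydrolyses only the N–Si bond.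

Step 3
Reactants: 5 3,5-dimethoxy-2-(trimethylsilyl)phenyl N-(propan-2-yl)carbamate
Product: 7 3,5-dimethoxy-2-(trimethylsilyl)phenyl trifluoromethanesulfonate, via 3,5-dimethoxy-2-(trimethylsilyl)phenol 6 (not isolated)
Conditions: DBU, Et2NH, MeCN, 40 °C; then PhNTf2, rt
Reagents that add atoms: N-phenylbis(trifluoromethanesulfonimide), O=S(=O)(N(c1ccccc1)S(=O)(=O)C(F)(F)F)C(F)(F)F
Why: E1cB cleavage: DBU deprotonates the carbamate N–H, the phenoxide of 6 is expelled and the isocyanate is scavenged by Et2NH as a urea; the amidinium phenoxide is triflated in the same flask, so the silyl phenol, which is prone to protodesilylation, is never isolated.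

Step 4
Reactants: 8 1,2,3,5-tetramethoxybenzene
Product: 9 2-iodo-1,3,4,5-tetramethoxybenzene
Conditions: NIS (1.05 equiv), CF3CO2H (10 mol%), MeCN, 0 °C to rt
Reagents that add atoms: N-iodosuccinimide, O=C1CCC(=O)N1I
Why: Electrophilic aromatic iodination; the only two C–H positions of 8 are equivalent and each is ortho to two methoxy groups and para to a third, so one equivalent of the iodinating agent should give a single mono-iodide.

Step 5
Reactants: 9 2-iodo-1,3,4,5-tetramethoxybenzene; 10 propiolic acid
Product: 11 3-(2,3,4,6-tetramethoxyphenyl)prop-2-ynoic acid
Conditions: Pd(PPh3)4 (5 mol%), DBU (2.5 equiv), DMSO, 35 °C; then aq HCl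
Reagents that add atoms: none
Why: Copper-free Sonogashira coupling: oxidative addition of 9 to zerovalent palladium, alkynyl transfer from the DBU propiolate and reductive elimination; working near room temperature without copper should keep the arylpropiolate from decarboxylating, and acidification liberates the acid.

Step 6
Reactants: 7 3,5-dimethoxy-2-(trimethylsilyl)phenyl trifluoromethanesulfonate; 11 3-(2,3,4,6-tetramethoxyphenyl)prop-2-ynoic acid
Product: 13 1-(2-hydroxy-4,6-dimethoxyphenyl)-3-(2,3,4,6-tetramethoxyphenyl)prop-2-yn-1-one, via 3,5-dimethoxybenzyne 12 (not isolated)
Conditions: 7 (1.5 equiv), CsF (4 equiv), THF, 125 °C (pressure-rated sealed tube); then aq NH4Cl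
Reagents that add atoms: none
Why: Fluoride attacks silicon in 7 and loss of triflate releases aryne 12 gradually, while CsF converts 11 into its caesium carboxylate. The carboxylate oxygen adds to the aryne carbon remote from the flanking methoxy group (future C8a), because that substituent makes this terminus the more electrophilic one by induction and angle distortion and stabilises the developing aryl anion on the neighbouring carbon (future C4a). The aryl anion then attacks the carbonyl of the ester just formed through a four-membered transition state, and the strained alkoxide opens to the phenoxide of 13; this anionic Fries-type O-to-C acyl shift amounts to insertion of the aryne into the acyl C–O bond and forms O1–C8a and C4a–C4. The closest known reaction type is the intermolecular C–O addition of carboxylic acids, arylpropiolic acids included, to arynes generated from silyl triflates with CsF in hot THF, which gives ortho-hydroxyaryl ketones. No ring is closed and no stereocentre is formed. Three selectivities are needed: the aryne regiochemistry, secured by the methoxy group ortho to the triple bond; acyl shift in preference to protonation of the aryl anion, secured by the aprotic medium, the buffering of the acid proton as bifluoride and the high temperature; and attack on the carbonyl and not on the alkyne, secured by the Z conformation of the aryl ester, which holds the alkyne away from the carbanion. Any part of the phenoxide that already closes to 14 in the hot fluoride medium is the product of step 7 and is carried forward with 13.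

Step 7
Reactants: 13 1-(2-hydroxy-4,6-dimethoxyphenyl)-3-(2,3,4,6-tetramethoxyphenyl)prop-2-yn-1-one
Product: 14 5,7-dimethoxy-2-(2,3,4,6-tetramethoxyphenyl)-4H-chromen-4-one
Conditions: K2CO3, dry acetone, reflux
Reagents that add atoms: none
Why: 6-endo-dig oxa-Michael addition of the phenoxide to the ynone β-carbon (O1–C2); attack there gives a carbonyl-stabilised allenolate, whereas the 5-exo mode would give an unstabilised vinyl anion that a dry aprotic medium cannot trap by protonation, so the chromenone and not the aurone should result.

Step 8
Reactants: 14 5,7-dimethoxy-2-(2,3,4,6-tetramethoxyphenyl)-4H-chromen-4-one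
Product: 16 3-hydroxy-5,7-dimethoxy-2-(2,3,4,6-tetramethoxyphenyl)-4H-chromen-4-one, via flavon-3-yl dimethyl boronate 15 (not isolated)
Conditions: LiN(i-Pr)2, THF, −78 °C; B(OMe)3, −78 to 0 °C; AcOH, 30% aq H2O2, 0 °C to rt
Reagents that add atoms: hydrogen peroxide, OO; trimethyl borate, COB(OC)OC (boron of 15 only)
Why: C3–H is the only vinylic C–H next to the C4 carbonyl and lithium amides are known to remove it from flavones at −78 °C, the amide being too weak a base to metalate the methoxy-flanked arene positions C6, C8 and C5′; the 3-lithio species is trapped as the borate 15 before it can ring-open, and peroxide induces the boron-to-oxygen 1,2-shift that gives the flavonol.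

Step 9
Reactants: 16 3-hydroxy-5,7-dimethoxy-2-(2,3,4,6-tetramethoxyphenyl)-4H-chromen-4-one
Product: 17 3,5,7-trimethoxy-2-(2,3,4,6-tetramethoxyphenyl)-4H-chromen-4-one
Conditions: MeI, K2CO3, acetone, reflux
Reagents that add atoms: iodomethane, CI
Why: Williamson etherification of the 3-hydroxyl, the only acidic group in 16.

Step 10
Reactants: 17 3,5,7-trimethoxy-2-(2,3,4,6-tetramethoxyphenyl)-4H-chromen-4-one
Product: 19 5-hydroxy-3,7-dimethoxy-2-(2,3,4,6-tetramethoxyphenyl)-4H-chromen-4-one, via C5 dichloroboryl ether 18 (not isolated)
Conditions: BCl3 (1.5 equiv), CH2Cl2, −78 to 0 °C; then H2O, 0 °C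
Reagents that add atoms: boron trichloride, ClB(Cl)Cl (BCl2 group of 18 only)
Why: Chelation-controlled ether cleavage: BCl3 binds the C4 carbonyl and the peri 5-methoxy oxygen in a six-membered chelate and chloride removes the methyl group (SN2) to give 18; the 3-methoxy group could only form a strained five-membered chelate and the ring B ethers have no carbonyl neighbour, so a small excess at low temperature should cleave the C5 ether only, and water then frees the phenol.

Step 11
Reactants: 19 5-hydroxy-3,7-dimethoxy-2-(2,3,4,6-tetramethoxyphenyl)-4H-chromen-4-one
Product: 20 2-(5-hydroxy-3,7-dimethoxy-4-oxo-4H-chromen-2-yl)-3,5-dimethoxycyclohexa-2,5-diene-1,4-dione (CNP0259413.0)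
Conditions: (NH4)2Ce(NO3)6 (2.5 equiv), MeCN–H2O, 0 °C
Reagents that add atoms: water, O
Why: Oxidative demethylation by tetravalent cerium: two one-electron oxidations of the most electron-rich ring, addition of water at C3′ and C6′ (the only para pair of methoxy groups) and loss of two molecules of methanol give the para-quinone; ring A is deactivated by the conjugated C4 carbonyl and its phenol is held in the hydrogen bond, and the quinone is made last because no later reagent would spare it.

Compound list

1 | 3,5-dimethoxyphenol | COc1cc(O)cc(OC)c1 | starting material
2 | 3,5-dimethoxyphenyl N-(propan-2-yl)carbamate | COc1cc(OC)cc(OC(=O)NC(C)C)c1 | intermediate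
3 | 3,5-dimethoxyphenyl N-(propan-2-yl)-N-(trimethylsilyl)carbamate | COc1cc(OC)cc(OC(=O)N(C(C)C)[Si](C)(C)C)c1 | intermediate (not isolated)
4 | 3,5-dimethoxy-2-(trimethylsilyl)phenyl N-(propan-2-yl)-N-(trimethylsilyl)carbamate | COc1cc(OC)c([Si](C)(C)C)c(OC(=O)N(C(C)C)[Si](C)(C)C)c1 | intermediate (not isolated)
5 | 3,5-dimethoxy-2-(trimethylsilyl)phenyl N-(propan-2-yl)carbamate | COc1cc(OC)c([Si](C)(C)C)c(OC(=O)NC(C)C)c1 | intermediate
6 | 3,5-dimethoxy-2-(trimethylsilyl)phenol | COc1cc(O)c([Si](C)(C)C)c(OC)c1 | intermediate (not isolated)
7 | 3,5-dimethoxy-2-(trimethylsilyl)phenyl trifluoromethanesulfonate | COc1cc(OC)c([Si](C)(C)C)c(OS(=O)(=O)C(F)(F)F)c1 | intermediate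
8 | 1,2,3,5-tetramethoxybenzene | COc1cc(OC)c(OC)c(OC)c1 | starting material
9 | 2-iodo-1,3,4,5-tetramethoxybenzene | COc1cc(OC)c(OC)c(OC)c1I | intermediate
10 | propiolic acid (prop-2-ynoic acid) | C#CC(=O)O | starting material
11 | 3-(2,3,4,6-tetramethoxyphenyl)prop-2-ynoic acid | OC(=O)C#Cc1c(OC)cc(OC)c(OC)c1OC | intermediate
12 | 3,5-dimethoxybenzyne (1,2-didehydro-3,5-dimethoxybenzene) | COC1=CC(OC)=CC#C1 | intermediate (not isolated)
13 | 1-(2-hydroxy-4,6-dimethoxyphenyl)-3-(2,3,4,6-tetramethoxyphenyl)prop-2-yn-1-one | COc1cc(O)c(C(=O)C#Cc2c(OC)cc(OC)c(OC)c2OC)c(OC)c1 | intermediate
14 | 5,7-dimethoxy-2-(2,3,4,6-tetramethoxyphenyl)-4H-chromen-4-one | COc1cc(OC)c2c(c1)oc(-c1c(OC)cc(OC)c(OC)c1OC)cc2=O | intermediate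
15 | dimethyl [5,7-dimethoxy-4-oxo-2-(2,3,4,6-tetramethoxyphenyl)-4H-chromen-3-yl]boronate | COB(OC)c1c(-c2c(OC)cc(OC)c(OC)c2OC)oc2cc(OC)cc(OC)c2c1=O | intermediate (not isolated)
16 | 3-hydroxy-5,7-dimethoxy-2-(2,3,4,6-tetramethoxyphenyl)-4H-chromen-4-one | COc1cc(OC)c2c(c1)oc(-c1c(OC)cc(OC)c(OC)c1OC)c(O)c2=O | intermediate
17 | 3,5,7-trimethoxy-2-(2,3,4,6-tetramethoxyphenyl)-4H-chromen-4-one | COc1cc(OC)c2c(c1)oc(-c1c(OC)cc(OC)c(OC)c1OC)c(OC)c2=O | intermediate
18 | 5-[(dichloroboranyl)oxy]-3,7-dimethoxy-2-(2,3,4,6-tetramethoxyphenyl)-4H-chromen-4-one | COc1cc(OB(Cl)Cl)c2c(c1)oc(-c1c(OC)cc(OC)c(OC)c1OC)c(OC)c2=O | intermediate (not isolated)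
19 | 5-hydroxy-3,7-dimethoxy-2-(2,3,4,6-tetramethoxyphenyl)-4H-chromen-4-one | COc1cc(O)c2c(c1)oc(-c1c(OC)cc(OC)c(OC)c1OC)c(OC)c2=O | intermediate
20 | 2-(5-hydroxy-3,7-dimethoxy-4-oxo-4H-chromen-2-yl)-3,5-dimethoxycyclohexa-2,5-diene-1,4-dione | COC1=CC(=O)C(c2oc3cc(OC)cc(O)c3c(=O)c2OC)=C(OC)C1=O | target

Total step count: 11 (steps 1–3 give 7, steps 4–5 give 11, step 6 joins them, steps 7–11 reach the target). Longest linear sequence: 9 steps (1 → 2 → 5 → 7 → 13 → 14 → 16 → 17 → 19 → 20).

Least certain steps

The key step (step 6). Most likely failures are protonation of the aryl anion before the acyl shift (plain O-arylation of the carboxylate), addition of the carbanion to the triple bond instead of the carbonyl, arylation of the product phenoxide by excess aryne, and decarboxylation of the caesium propiolate at 125 °C. The fallback delivers the acyl group to a preformed aryllithium; it sets out from 2 and 11 and returns at 14. 11 would be converted (EDC·HCl, MeNHOMe·HCl, N-methylmorpholine, CH2Cl2, 0 °C) into N-methoxy-N-methyl-3-(2,3,4,6-tetramethoxyphenyl)prop-2-ynamide F1. 2 would be N-silylated and lithiated at C2 as in step 2, and the aryllithium acylated with F1 at −78 °C to give, after acidic work-up, 3,5-dimethoxy-2-[3-(2,3,4,6-tetramethoxyphenyl)prop-2-ynoyl]phenyl N-(propan-2-yl)carbamate F2. DBU and Et2NH in MeCN at 40 °C would then unmask the phenoxide while the amine adds reversibly to the ynone, and the six-membered ring should close with loss of the amine to give 14.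

Step 2. The risk is metalation at C4 between the two methoxy groups, or incomplete N-silylation followed by anionic Fries rearrangement of the lithiated carbamate. The fallback fixes the position with a halogen; it sets out from 1 and returns at 7. NBS in CH2Cl2 at −78 °C would give 2-bromo-3,5-dimethoxyphenol F3 after chromatographic removal of the regioisomer brominated between the two methoxy groups. (Me3Si)2NH in hot THF would give (2-bromo-3,5-dimethoxyphenoxy)trimethylsilane F4. n-BuLi at −78 °C would effect bromine–lithium exchange and retro-Brook O-to-C silyl shift to the lithium salt of 6, which Tf2O would convert into 7.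

Step 5. The risk is slow oxidative addition to the di-ortho-substituted, electron-rich iodide, which would force temperatures at which the propiolate decarboxylates or couples twice. The fallback builds the alkyne from an aldehyde (Corey–Fuchs); it sets out from 8 and returns at 11. Vilsmeier–Haack formylation (POCl3, DMF) would give 2,3,4,6-tetramethoxybenzaldehyde F5. CBr4 and PPh3 in CH2Cl2 would give 2-(2,2-dibromoethenyl)-1,3,4,5-tetramethoxybenzene F6. n-BuLi (2.2 equiv, THF, −78 °C) followed by CO2 and acidification would give 11.

Step 8. The risk is ring opening of the 3-lithio species by β-elimination of O1 before it is trapped, or metalation at C5′. The fallback oxidises the C2–C3 double bond electrophilically; it sets out from 14 and returns at 16. Dimethyldioxirane in acetone/CH2Cl2 at 0 °C would give racemic 2,3-epoxy-5,7-dimethoxy-2-(2,3,4,6-tetramethoxyphenyl)chroman-4-one F7 (oxirane necessarily cis-fused). A catalytic amount of p-TsOH in CH2Cl2 would open the epoxide at C2 and give 16 by loss of the C3 proton.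

Step 10. The risk is loss of chemoselectivity: cleavage of the 3-methoxy group (through its five-membered chelate) or of the crowded 3′-methoxy group together with the 5-methoxy group. The fallback removes the competition between the two ethers next to the carbonyl by changing the order of events; it sets out from 16 and returns at 19. BCl3 (2.5 equiv, CH2Cl2, −78 to 0 °C) on 16 would give 3,5-dihydroxy-7-methoxy-2-(2,3,4,6-tetramethoxyphenyl)-4H-chromen-4-one F8. One equivalent of MeI with K2CO3 in acetone at rt would methylate the 3-hydroxyl and leave the strongly chelated, less acidic 5-hydroxyl, giving 19.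

Step 11. The risk is oxidation of the free phenol ring (oxidative coupling or over-oxidation), or formation of an ortho-quinone from two adjacent ring B ethers. The fallback masks the phenol during the oxidation; it sets out from 19 and returns at 20. Ac2O, pyridine and DMAP would give 3,7-dimethoxy-4-oxo-2-(2,3,4,6-tetramethoxyphenyl)-4H-chromen-5-yl acetate F9. (NH4)2Ce(NO3)6 in MeCN–H2O at 0 °C would give 2-(2,4-dimethoxy-3,6-dioxocyclohexa-1,4-dien-1-yl)-3,7-dimethoxy-4-oxo-4H-chromen-5-yl acetate F10. Catalytic HCl in methanol at rt would remove the peri acetate by transesterification; methoxy exchange at the quinone is degenerate in this solvent, and 20 should result.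

Further compounds

F1 | step 6 | N-methoxy-N-methyl-3-(2,3,4,6-tetramethoxyphenyl)prop-2-ynamide | CON(C)C(=O)C#Cc1c(OC)cc(OC)c(OC)c1OC
F2 | step 6 | 3,5-dimethoxy-2-[3-(2,3,4,6-tetramethoxyphenyl)prop-2-ynoyl]phenyl N-(propan-2-yl)carbamate | COc1cc(OC)c(C(=O)C#Cc2c(OC)cc(OC)c(OC)c2OC)c(OC(=O)NC(C)C)c1
F3 | step 2 | 2-bromo-3,5-dimethoxyphenol | COc1cc(O)c(Br)c(OC)c1
F4 | step 2 | (2-bromo-3,5-dimethoxyphenoxy)trimethylsilane | COc1cc(O[Si](C)(C)C)c(Br)c(OC)c1
F5 | step 5 | 2,3,4,6-tetramethoxybenzaldehyde | COc1cc(OC)c(OC)c(OC)c1C=O
F6 | step 5 | 2-(2,2-dibromoethenyl)-1,3,4,5-tetramethoxybenzene | COc1cc(OC)c(OC)c(OC)c1C=C(Br)Br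
F7 | step 8 | rac-2,3-epoxy-5,7-dimethoxy-2-(2,3,4,6-tetramethoxyphenyl)chroman-4-one (cis-fused oxirane, one enantiomer drawn) | COc1cc(OC)c2C(=O)[C@@H]3O[C@]3(c3c(OC)cc(OC)c(OC)c3OC)Oc2c1
F8 | step 10 | 3,5-dihydroxy-7-methoxy-2-(2,3,4,6-tetramethoxyphenyl)-4H-chromen-4-one | COc1cc(O)c2c(c1)oc(-c1c(OC)cc(OC)c(OC)c1OC)c(O)c2=O
F9 | step 11 | 3,7-dimethoxy-4-oxo-2-(2,3,4,6-tetramethoxyphenyl)-4H-chromen-5-yl acetate | COc1cc(OC(C)=O)c2c(c1)oc(-c1c(OC)cc(OC)c(OC)c1OC)c(OC)c2=O
F10 | step 11 | 2-(2,4-dimethoxy-3,6-dioxocyclohexa-1,4-dien-1-yl)-3,7-dimethoxy-4-oxo-4H-chromen-5-yl acetate | COC1=CC(=O)C(c2oc3cc(OC)cc(OC(C)=O)c3c(=O)c2OC)=C(OC)C1=O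
A1 | alternative 1 | 5,7-dihydroxy-3-methoxy-2-(2,3,4,6-tetramethoxyphenyl)-4H-chromen-4-one | COc1cc(OC)c(-c2oc3cc(O)cc(O)c3c(=O)c2OC)c(OC)c1OC
A2 | alternative 1 | phloroglucinol (benzene-1,3,5-triol) | Oc1cc(O)cc(O)c1
A3 | alternative 1 | ethyl 2-methoxy-3-oxo-3-(2,3,4,6-tetramethoxyphenyl)propanoate (racemic) | CCOC(=O)C(OC)C(=O)c1c(OC)cc(OC)c(OC)c1OC
A4 | alternative 2 | (Z)-2-methoxy-3-(2,3,4,6-tetramethoxyphenyl)-1-(2,4,6-trihydroxyphenyl)prop-2-en-1-one | O=C(/C(OC)=C/c1c(OC)cc(OC)c(OC)c1OC)c1c(O)cc(O)cc1O
A5 | alternative 2 | 4-hydroxy-6-[(3Z)-3-methoxy-2-oxo-4-(2,3,4,6-tetramethoxyphenyl)but-3-en-1-yl]-2H-pyran-2-one | O=C1C=C(O)C=C(CC(=O)/C(OC)=C/c2c(OC)cc(OC)c(OC)c2OC)O1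
A6 | alternative 3 | 1-[2,4-dimethoxy-6-(methoxymethoxy)phenyl]-2-methoxy-3-(2,3,4,6-tetramethoxyphenyl)propane-1,3-dione (racemic) | COCOc1cc(OC)cc(OC)c1C(=O)C(OC)C(=O)c1c(OC)cc(OC)c(OC)c1OC
A7 | alternative 3 | 2-iodo-1,5-dimethoxy-3-(methoxymethoxy)benzene | COCOc1cc(OC)cc(OC)c1I
A8 | alternative 3 | 2-methoxy-1-(2,3,4,6-tetramethoxyphenyl)ethan-1-one | COCC(=O)c1c(OC)cc(OC)c(OC)c1OC
A9 | alternative 3 | carbon monoxide | [C-]#[O+]
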